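**Strategy**

The whole route rests on cutting the bond between C1 of the 2-methoxy-4-methylphenyl ring and the fully substituted carbinol carbon, which also carries a hydroxyl and two CH2O arms. That carbon is made the lithiated carbon of a 2-(benzyloxymethyl)oxirane: it adds to the boron of the aryl pinacol boronate, and the aryl ring then shifts from boron to carbon while the epoxide C–O bond breaks. One operation thus forms the aryl–carbon bond, releases one CH2OH arm and leaves boron on the carbinol carbon as a latent tertiary hydroxyl. The precursors are the arylboronic ester and an oxiranyllithium generated by tin–lithium exchange from a regiodefined stannyl epoxide.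

Key step: step 5

Remark: the target is achiral (its carbinol carbon bears two identical isobutyryloxymethyl arms), so compounds 7 to 11 are carried as racemates and the stereocentre vanishes at triol 12.

**Route**

Step 1
Reactants: 1 (2-methoxy-4-methylphenyl)boronic acid
Product: 2 2-(2-methoxy-4-methylphenyl)-4,4,5,5-tetramethyl-1,3,2-dioxaborolane
Conditions: pinacol, toluene, reflux, Dean–Stark
Reagents that add atoms: pinacol, CC(C)(O)C(C)(C)O
Why: Boronic ester formation by condensation of the boronic acid with a 1,2-diol is driven to completion by azeotropic removal of water and touches neither the aryl ether nor the ring.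

Step 2
Reactants: 3 2,3-dibromoprop-1-ene
Product: 4 benzyl 2-bromoallyl ether
Conditions: BnOH, NaH, THF, 0 °C → rt
Reagents that add atoms: benzyl alcohol, OCc1ccccc1
Why: Williamson ether synthesis, in which sodium benzyloxide displaces the allylic bromide by SN2 while the vinylic C–Br bond is inert to alkoxide at room temperature.

Step 3
Reactants: 4 benzyl 2-bromoallyl ether
Product: 6 [3-(benzyloxy)prop-1-en-2-yl]tributylstannane, via 3-(benzyloxy)prop-1-en-2-yllithium 5 (not isolated)
Conditions: t-BuLi (2 equiv), Et2O, −78 °C; then Bu3SnCl, −78 °C → rt
Reagents that add atoms: tributyltin chloride, CCCC[Sn](Cl)(CCCC)CCCC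
Why: Bromine–lithium exchange on the vinylic bromide is fast at −78 °C, where loss of benzyloxide and benzylic deprotonation are slow, and stannylation of the vinyllithium occurs at the carbon that carried bromine, so the 2-stannyl regiochemistry is fixed by the halide.

Step 4
Reactants: 6 [3-(benzyloxy)prop-1-en-2-yl]tributylstannane
Product: 7 racemic 2-[(benzyloxy)methyl]-2-(tributylstannyl)oxirane
Conditions: mCPBA, Na2HPO4, CH2Cl2, 0 °C
Reagents that add atoms: mCPBA, OOC(=O)c1cccc(Cl)c1
Why: Prilezhaev epoxidation, in which the electron-releasing C–Sn bond makes the 1,1-disubstituted alkene nucleophilic enough for concerted oxygen transfer at 0 °C, the phosphate buffer keeps the carboxylic acid from cleaving the C–Sn bond, and the new stereocentre forms racemic, which is of no consequence.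

Step 5
Reactants: 7 racemic 2-[(benzyloxy)methyl]-2-(tributylstannyl)oxirane; 2 2-(2-methoxy-4-methylphenyl)-4,4,5,5-tetramethyl-1,3,2-dioxaborolane
Product: 10 racemic 3-(benzyloxy)-2-(2-methoxy-4-methylphenyl)-2-(4,4,5,5-tetramethyl-1,3,2-dioxaborolan-2-yl)propan-1-ol, via 2-(benzyloxymethyl)oxiran-2-yllithium 8 (not isolated), via lithium aryl(oxiranyl)pinacolatoborate 9 (not isolated)
Conditions: n-BuLi (slight deficit to 7), THF, −95 °C, 10 min; then 2, −95 → 0 °C; sat. aq NH4Cl
Reagents that add atoms: none
Why: n-BuLi attacks tin in 7 and releases the oxiranyllithium 8 together with Bu4Sn; 8 adds to the empty p orbital of boron in 2 to give the tetracoordinate boronate 9, and on warming the aryl group moves with its bonding electron pair from boron to the epoxide carbon, antiperiplanar to the ring C–O bond that breaks, to leave the lithium alkoxide of 10, which NH4Cl protonates. The closest known reaction type is the homologation of boronic esters with lithiated epoxides (lithiation–borylation followed by 1,2-metallate rearrangement), in which oxiranyllithiums made by deprotonation or by metal exchange are captured by boronic esters in the same way. No ring is closed; the three-membered ring opens and its strain drives the migration. The boron-bearing carbon becomes a stereocentre, formed racemic because 7 is racemic, and no control is needed since it ceases to be stereogenic once the two arms are alike in 12. The step needs capture of the short-lived carbenoid 8 by boron ahead of its α-elimination, secured by exchange at −95 °C, brief ageing and immediate addition of 2, with n-BuLi kept in slight deficit to 7 so that none is left to butylate 2; it also needs carbon rather than pinacol oxygen to migrate, which the electron-rich anisyl group favours. Elimination of boron and the β-oxygen to an alkene is held back by quenching cold as soon as the migration is over and by oxidising 10 without delay.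

Step 6
Reactants: 10 racemic 3-(benzyloxy)-2-(2-methoxy-4-methylphenyl)-2-(4,4,5,5-tetramethyl-1,3,2-dioxaborolan-2-yl)propan-1-ol
Product: 11 racemic 3-(benzyloxy)-2-(2-methoxy-4-methylphenyl)propane-1,2-diol
Conditions: 30% aq H2O2, 2 M NaOH, THF, 0 °C → rt
Reagents that add atoms: hydrogen peroxide, OO
Why: Oxidation of the C–B bond (hydroperoxide adds to boron, the tertiary benzylic carbon migrates from boron to oxygen, the borate ester is hydrolysed) places the hydroxyl on the carbon that held boron, and rapid capture of boron by hydroperoxide leaves little room for boron–oxygen elimination.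

Step 7
Reactants: 11 racemic 3-(benzyloxy)-2-(2-methoxy-4-methylphenyl)propane-1,2-diol
Product: 12 2-(2-methoxy-4-methylphenyl)propane-1,2,3-triol
Conditions: H2 (1 atm), 10% Pd/C, EtOAc/EtOH, rt
Reagents that add atoms: none
Why: Catalytic hydrogenolysis of the O-benzyl ether under neutral conditions should leave the hindered, non-activated tertiary benzylic hydroxyl in place, and removal of the benzyl group makes the two arms identical.

Step 8
Reactants: 12 2-(2-methoxy-4-methylphenyl)propane-1,2,3-triol
Product: 13 2-hydroxy-2-(2-methoxy-4-methylphenyl)propane-1,3-diyl bis(2-methylpropanoate)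
Conditions: i-PrCOCl (2.2 equiv), pyridine, CH2Cl2, −20 → 0 °C
Reagents that add atoms: isobutyryl chloride, CC(C)C(Cl)=O
Why: Acylation (nucleophilic acyl substitution) of the two primary hydroxyls with pyridine as base, while the tertiary benzylic hydroxyl next to an ortho-substituted ring is far less reactive and should stay free at low temperature without an acyl-transfer catalyst.

**Compound list**

1 | (2-methoxy-4-methylphenyl)boronic acid | COc1cc(C)ccc1B(O)O | starting material
2 | 2-(2-methoxy-4-methylphenyl)-4,4,5,5-tetramethyl-1,3,2-dioxaborolane | COc1cc(C)ccc1B1OC(C)(C)C(C)(C)O1 | intermediate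
3 | 2,3-dibromoprop-1-ene | C=C(Br)CBr | starting material
4 | benzyl 2-bromoallyl ether, {[(2-bromoprop-2-en-1-yl)oxy]methyl}benzene | C=C(Br)COCc1ccccc1 | intermediate
5 | 3-(benzyloxy)prop-1-en-2-yllithium | [Li]C(=C)COCc1ccccc1 | intermediate (not isolated)
6 | [3-(benzyloxy)prop-1-en-2-yl]tributylstannane | CCCC[Sn](CCCC)(CCCC)C(=C)COCc1ccccc1 | intermediate
7 | racemic 2-[(benzyloxy)methyl]-2-(tributylstannyl)oxirane | CCCC[Sn](CCCC)(CCCC)C1(COCc2ccccc2)CO1 | intermediate
8 | racemic 2-(benzyloxymethyl)oxiran-2-yllithium | [Li]C1(COCc2ccccc2)CO1 | intermediate (not isolated)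
9 | racemic lithium [2-(benzyloxymethyl)oxiran-2-yl](2-methoxy-4-methylphenyl)(pinacolato)borate | [Li+].COc1cc(C)ccc1[B-]1(OC(C)(C)C(C)(C)O1)C1(COCc2ccccc2)CO1 | intermediate (not isolated)
10 | racemic 3-(benzyloxy)-2-(2-methoxy-4-methylphenyl)-2-(4,4,5,5-tetramethyl-1,3,2-dioxaborolan-2-yl)propan-1-ol | COc1cc(C)ccc1C(CO)(COCc1ccccc1)B1OC(C)(C)C(C)(C)O1 | intermediate
11 | racemic 3-(benzyloxy)-2-(2-methoxy-4-methylphenyl)propane-1,2-diol | COc1cc(C)ccc1C(O)(CO)COCc1ccccc1 | intermediate
12 | 2-(2-methoxy-4-methylphenyl)propane-1,2,3-triol (achiral) | COc1cc(C)ccc1C(O)(CO)CO | intermediate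
13 | 2-hydroxy-2-(2-methoxy-4-methylphenyl)propane-1,3-diyl bis(2-methylpropanoate) (achiral) | COc1cc(C)ccc1C(O)(COC(=O)C(C)C)COC(=O)C(C)C | target

**Step count**

Total steps: 8. Longest linear sequence: 7 steps (steps 2 to 8, from 3 to 13).

**Steps most likely to fail**

Step 5. The oxiranyllithium may decompose by α-elimination before it reaches boron, boronate formation between two hindered partners may be slow, or boron and the β-oxygen may be lost together after the migration. The fallback sets out from 1 and 4 and forms the same aryl–carbon bond by cross-coupling. A Suzuki–Miyaura coupling (Pd(PPh3)4, K2CO3, dioxane/H2O, 80 °C) should give 1-[3-(benzyloxy)prop-1-en-2-yl]-2-methoxy-4-methylbenzene F1. An Upjohn dihydroxylation of this 1,1-disubstituted alkene (OsO4 cat., NMO, acetone/H2O, rt) should then give the diol, so the detour comes back to the route at 11.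

Step 4. The vinyl C–Sn bond may be cleaved by the carboxylic acid formed during the epoxidation, or the stannyl epoxide may open under acid during work-up and chromatography. The fallback sets out from 3 and places the oxygen by a hydroxyl-directed, acid-free epoxidation before the benzyl group is introduced. Hydrolysis of the allylic bromide (aq K2CO3, reflux) should give 2-bromoprop-2-en-1-ol F2. Formation of the O,C-dilithio species (t-BuLi, 3 equiv, Et2O, −78 → 0 °C) and quenching with Bu3SnCl should give 2-(tributylstannyl)prop-2-en-1-ol F3. Epoxidation with VO(acac)2 (cat.) and tert-butyl hydroperoxide (CH2Cl2, 0 °C) should give racemic [2-(tributylstannyl)oxiran-2-yl]methanol F4. Benzylation (NaH, BnBr, THF, 0 °C) should not be harmed by epoxide migration, which is degenerate here, and comes back to the route at 7.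

Step 3. The vinyllithium may lose lithium benzyloxide to give an allene, or may be quenched by proton transfer from the benzylic position, before tin is introduced. The fallback sets out from 4 and avoids any organolithium. Palladium-catalysed stannylation of the vinyl bromide with hexabutyldistannane (Bu3SnSnBu3, Pd(PPh3)4, toluene, 100 °C) should give the vinylstannane directly, so it comes back to the route at 6 and makes no new compound (F0).

**Further compounds**

F1 | step 5 | 1-[3-(benzyloxy)prop-1-en-2-yl]-2-methoxy-4-methylbenzene | COc1cc(C)ccc1C(=C)COCc1ccccc1
F2 | step 4 | 2-bromoprop-2-en-1-ol | C=C(Br)CO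
F3 | step 4 | 2-(tributylstannyl)prop-2-en-1-ol | CCCC[Sn](CCCC)(CCCC)C(=C)CO
F4 | step 4 | racemic [2-(tributylstannyl)oxiran-2-yl]methanol | CCCC[Sn](CCCC)(CCCC)C1(CO)CO1
F0 | step 3 | none | none
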